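## Structural features

The target is a flavonol with no stereocentre: ring A (benzene, C4a to C8a) is fused to ring C (a 3-hydroxy-4-pyranone made of O1, C2, C3 and C4), and ring B, a para-disubstituted benzene, is attached at C2. Ring A is a 1,2,3,5-tetraoxygenated benzene in which O1 (on C8a), the methoxy group on C8 and the hydroxyl on C7 are contiguous, the hydroxyl on C5 stands alone and only C6 bears hydrogen. The two oxygens ortho to C4a (O1 and the C5 hydroxyl) differ only in their neighbours, so a ring closure onto a 2,6-dihydroxyaryl ketone can give the 8-methoxy or the 6-methoxy isomer, and acid can interconvert the two by ring opening and reclosure. Ring C carries three adjacent oxidised carbons, C2 (bound to O1), C3 (hydroxyl) and C4 (carbonyl); the C3–C4 bond joins two oxygen-bearing carbons of like polarity, and the flavonol is the enol of a chromane-3,4-dione. The key step exploits this feature: C4 enters as an aldehyde that is turned into an acyl anion, C3 is an ester carbon, and forming the C3–C4 bond closes ring C at its final oxidation level. The fragile groups are the aryl prenyl ether on ring B (lost under Brønsted or Lewis acid, attacked by electrophilic oxidants and by hydrogenation), the flavonol enol (cleaved by base in the presence of oxygen) and the two free phenols of ring A, which need masks that come off without acid or hydrogen. The real difficulty is therefore regiochemical and chemoselective: the single methyl ether must sit on the C8 oxygen, the C3 oxygen must arrive without an oxidant, and three hydroxyls must be released while the fourth stays prenylated.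

## Logic of the disconnections

13 from 12. The two O–CH2 bonds of the allyl ethers on the C5 and C7 oxygens are cut. These phenols must be masked while O1 is alkylated and while the carbene acts on the aldehyde, and an allyl ether comes off with zerovalent palladium under neutral conditions, without acid, oxidant or hydrogen. The gain in atoms is small, but it is what makes the end game chemoselective. The forward step must distinguish two unsubstituted allyl ethers from the trisubstituted prenyl ether on ring B.

12 from 9 (key disconnection). The C3–C4 bond of ring C is cut between the enol carbon and the carbonyl carbon. Both carbons are oxidised, so no ordinary enolate disconnection fits; with C4 as an aromatic aldehyde converted into an acyl anion and C3 as an ester, the bond is a union of two acceptor carbons by polarity reversal. The gain is that the heterocycle, its C3 oxygen and its oxidation level all collapse into the open aryl ether 9 with two ordinary functional groups, and no oxidation is needed next to the prenyl double bond. The demand is that the carbene-derived acyl anion of a crowded, electron-rich aldehyde attacks an ester through a six-membered transition state faster than the ester enolate adds to the aldehyde.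

9 from 5 and 8. The O1–C2 ether bond is cut, which divides the molecule into its ring A and ring B halves. This makes the route convergent and ties O1 to a phenol that is already defined: 5 has a single free hydroxyl, the one next to the methoxy group, so no 6-methoxy isomer can arise. The demand is an SN2 reaction of a hindered, chelated phenoxide with a secondary benzylic bromide.

5 from 4. The O–CH3 bond on the future C8 oxygen is cut, leaving a catechol whose two hydroxyls differ in their relation to the formyl group. The gain is that the methyl ether is placed by the intrinsic difference between a chelated and a non-chelated hydroxyl, with no extra protecting group. The demand is methylation of the non-chelated hydroxyl only.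

4 from 2. The C–O bond at the future C8 is traced back to a C–CHO bond. In the target the C8 oxygen and the C4 carbon are both ortho to O1; in 2 they are the two equivalent formyl groups that flank the free hydroxyl, so symmetry replaces a regiochemical decision. The gain is that a benzene ring with five different substituents reduces to a symmetrical dialdehyde. The demand is oxidation of one formyl group and not the second.

2 from 1. The two O–allyl bonds on the oxygens that become the C5 and C7 oxygens are cut, leading to a symmetrical starting material. The demand is that the hydroxyl between the two formyl groups stays free, which its double chelation and its crowding should ensure.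

8 from 7, and 7 from 6. The C–Br bond is traced to the C–OH bond of the α-hydroxy ester 7, and the O–CH2 bond of the prenyl ether is cut. The prenyl group thus enters at the start, on the only phenol present, which removes any need for a selective late prenylation of a polyphenol. The demands are alkylation of the phenol in the presence of the secondary alcohol and a bromination that runs without acid.

## Other disconnections considered

Alternative 1: the first plan to come to mind cuts O1–C2 and the C3–OH bond. An aldol condensation turns acetophenone A1 into chalcone A2, and the forward key step is the Algar–Flynn–Oyamada oxidation of A2 with alkaline H2O2, which closes ring C and installs the C3 hydroxyl together. The chosen plan is preferred on three grounds. In A2 the alkoxy group ortho to the ketone (the future C5 oxygen) twists the enone out of the ring plane, a situation in which this oxidation tends to divert toward five-membered aurones. The C3 oxygen is delivered by an oxidant, whereas the chosen ring closure needs none. A1 also demands the same ring A regiocontrol as 5, so no steps are saved.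

Alternative 2: a biomimetic fold of ring A. The C7–C8 bond is cut. Pyranone A3 already contains rings B and C; it carries a methoxymethyl group on the carbon that becomes C8a and a 3-oxopropanoate chain on the carbon that becomes C4a. A Claisen condensation of the methoxymethyl carbanion onto the ester, followed by enolisation, would give ring A of A4 with the C5 and C7 hydroxyls free and the methyl ether unambiguously at C8. The idea sets the ring A pattern by construction. However, the β-keto ester of A3 is deprotonated long before the methoxymethyl group, so the closure would have to run through a dianion onto a deactivated ester. A3 is also a fully substituted pyranone that would itself take most of a synthesis to assemble. The chosen plan reaches the same regiochemical certainty in three steps from symmetrical 1.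

Alternative 3: an oxygen-first annulation that uses the latent symmetry of ring A. The O1–C2 and C4–C4a bonds are cut. Symmetrical resorcinol A5 opens glycidic ester A6 at its benzylic carbon to give ether A7. An intramolecular Friedel–Crafts acylation at the only free position ortho to the new ether closes ring C to dihydroflavonol A8, and a dehydrogenation then gives the flavonol. Symmetry again removes the 6- versus 8-methoxy question. Against it, the acylation needs a strong Brønsted or Lewis acid that the prenyl ether would not survive, and the electron-rich ring of A5 can attack A6 through carbon instead of oxygen. Ring C is also reached in three operations at the wrong oxidation level, where the chosen key step needs one.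

Key step: step 7

Assumption: 1 and 6 are treated as purchasable catalogue compounds, and every compound that carries the benzylic stereocentre is used as the racemate, which is immaterial because that centre becomes trigonal in step 7.

## Steps

Step 1
Reactants: 1 2,4,6-trihydroxybenzene-1,3-dicarbaldehyde
Product: 2 2-hydroxy-4,6-bis(prop-2-en-1-yloxy)benzene-1,3-dicarbaldehyde
Conditions: allyl bromide (2.1 equiv), K2CO3 (2.2 equiv), DMF, 0 °C to rt
Reagents that add atoms: allyl bromide (3-bromoprop-1-ene), C=CCBr
Why: Williamson ether synthesis; the hydroxyls on C4 and C6 are each para to one formyl group and are the most acidic and least hindered, whereas the C2 hydroxyl lies between both formyl groups, is chelated by them and should stay free. The product is symmetrical, so its two formyl groups are equivalent.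

Step 2
Reactants: 2 2-hydroxy-4,6-bis(prop-2-en-1-yloxy)benzene-1,3-dicarbaldehyde
Product: 4 2,3-dihydroxy-4,6-bis(prop-2-en-1-yloxy)benzaldehyde, via formate ester 3 (not isolated)
Conditions: H2O2 (30% aq, 1.05 equiv), NaOH (2.5 equiv), THF–H2O, 0 °C, argon; then 1 M HCl
Reagents that add atoms: hydrogen peroxide, OO
Why: Dakin oxidation of an ortho-hydroxybenzaldehyde: hydroperoxide adds to one of the two equivalent formyl groups, the electron-rich aryl group migrates to oxygen and formate ester 3 is hydrolysed in the flask. After the first oxidation the ring is a catecholate whose remaining formyl group is far less electrophilic, so one equivalent of oxidant should stop at 4; the unactivated allyl double bonds are inert to alkaline peroxide.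

Step 3
Reactants: 4 2,3-dihydroxy-4,6-bis(prop-2-en-1-yloxy)benzaldehyde
Product: 5 2-hydroxy-3-methoxy-4,6-bis(prop-2-en-1-yloxy)benzaldehyde
Conditions: NaH (2.1 equiv), DMF, 0 °C, argon; MeI (1.0 equiv), 0 °C to rt; aq NH4Cl
Reagents that add atoms: iodomethane, CI
Why: Williamson methylation under double deprotonation: the phenoxide oxygen on C2 is conjugated to and chelated by the formyl group, so the non-conjugated oxygen on C3 is the more nucleophilic and should take the single equivalent of MeI, as in the established 3-O-alkylation of 2,3-dihydroxybenzaldehyde. This places the methyl ether next to the one hydroxyl that will become O1.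

Step 4
Reactants: 6 methyl 2-hydroxy-2-(4-hydroxyphenyl)acetate
Product: 7 methyl 2-hydroxy-2-{4-[(3-methylbut-2-en-1-yl)oxy]phenyl}acetate
Conditions: prenyl bromide (1.1 equiv), K2CO3, acetone, 50 °C
Reagents that add atoms: prenyl bromide (1-bromo-3-methylbut-2-ene), CC(C)=CCBr
Why: Williamson ether synthesis; carbonate deprotonates only the phenol, so the secondary alcohol is left untouched, and the phenoxide attacks the primary carbon of the allylic bromide.

Step 5
Reactants: 7 methyl 2-hydroxy-2-{4-[(3-methylbut-2-en-1-yl)oxy]phenyl}acetate
Product: 8 methyl 2-bromo-2-{4-[(3-methylbut-2-en-1-yl)oxy]phenyl}acetate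
Conditions: CBr4 (1.2 equiv), PPh3 (1.2 equiv), CH2Cl2, 0 °C
Reagents that add atoms: tetrabromomethane, BrC(Br)(Br)Br
Why: Appel reaction of a secondary benzylic α-hydroxy ester; the neutral conditions spare the prenyl ether, and the reactive racemic bromide is used without storage.

Step 6
Reactants: 5 2-hydroxy-3-methoxy-4,6-bis(prop-2-en-1-yloxy)benzaldehyde; 8 methyl 2-bromo-2-{4-[(3-methylbut-2-en-1-yl)oxy]phenyl}acetate
Product: 9 methyl 2-[2-formyl-6-methoxy-3,5-bis(prop-2-en-1-yloxy)phenoxy]-2-{4-[(3-methylbut-2-en-1-yl)oxy]phenyl}acetate
Conditions: K2CO3 (1.5 equiv), DMF, rt
Reagents that add atoms: none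
Why: Williamson ether synthesis (SN2 at a benzylic α-bromo ester) with the only free phenol of 5; it forms the O1–C2 bond on the oxygen next to the methoxy group, so the ring A pattern is fixed before ring C exists. Room temperature is kept to limit aldol addition of the new ester enolate to the formyl group.

Step 7
Reactants: 9 methyl 2-[2-formyl-6-methoxy-3,5-bis(prop-2-en-1-yloxy)phenoxy]-2-{4-[(3-methylbut-2-en-1-yl)oxy]phenyl}acetate
Product: 12 3-hydroxy-8-methoxy-2-{4-[(3-methylbut-2-en-1-yl)oxy]phenyl}-5,7-bis(prop-2-en-1-yloxy)-4H-chromen-4-one, via Breslow intermediate 10 (not isolated), via chromane-3,4-dione 11 (not isolated)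
Conditions: 1,4-dimethyl-1,2,4-triazolium iodide (20 mol %), DBU (1.3 equiv), THF, argon, rt to 45 °C; then aq citric acid
Reagents that add atoms: none
Why: Proposed new method: the triazolylidene set free by DBU adds to the formyl group of 9 and proton transfer gives the Breslow intermediate 10, an acyl anion equivalent at C4 that attacks the ester carbon (the future C3) in a six-membered transition state; loss of methoxide and release of the carbene give dione 11, and enolisation of its acidic C2–H gives the aromatic 3-hydroxy-4-pyranone 12. The closest known reaction types are the carbene-catalysed intramolecular crossed benzoin reaction of 2-(2-oxoalkoxy)benzaldehydes to 3-hydroxychroman-4-ones and the carbene-catalysed aldehyde–nitrile coupling of 2-(cyanomethoxy)benzaldehydes to 3-aminochromones, in which the same intermediate attacks a ketone or a carboxyl-level carbon through the same ring size; an ester as the acceptor is the untested element. Ring C is the only ring closed, by C3–C4 bond formation in the 6-exo-trig mode. No stereocentre is created, and the racemic centre of 9 is erased on enolisation. The step needs acylation to win over intramolecular aldol addition of the ester enolate to the aldehyde; that aldol adduct has a quaternary C2, cannot dehydrate and should revert, whereas acylation is made irreversible by methoxide loss and by formation of the flavonol anion, which is why more than one equivalent of base is used. The α-aryloxy group raises the electrophilicity of the ester, the small N-methyl carbene is chosen to reach the di-ortho-substituted aldehyde, and the same crowding should suppress intermolecular benzoin dimerisation.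

Step 8
Reactants: 12 3-hydroxy-8-methoxy-2-{4-[(3-methylbut-2-en-1-yl)oxy]phenyl}-5,7-bis(prop-2-en-1-yloxy)-4H-chromen-4-one
Product: 13 3,5,7-trihydroxy-8-methoxy-2-{4-[(3-methylbut-2-en-1-yl)oxy]phenyl}-4H-chromen-4-one
Conditions: Pd(PPh3)4 (5 mol %), morpholine (6 equiv), THF, rt, argon; then aq citric acid
Reagents that add atoms: none
Why: Tsuji–Trost deallylation: zerovalent palladium ionises the two unsubstituted allyl aryl ethers, whose phenoxide leaving groups are stabilised by the pyranone carbonyl, and morpholine traps the allyl unit. The prenyl ether, with its trisubstituted double bond, should bind and ionise far more slowly and survive; no acid, oxidant or hydrogen is involved.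

## Compound list

1 | 2,4,6-trihydroxybenzene-1,3-dicarbaldehyde | O=Cc1c(O)cc(O)c(C=O)c1O | starting material
2 | 2-hydroxy-4,6-bis(prop-2-en-1-yloxy)benzene-1,3-dicarbaldehyde | O=Cc1c(OCC=C)cc(OCC=C)c(C=O)c1O | intermediate
3 | 3-formyl-2-hydroxy-4,6-bis(prop-2-en-1-yloxy)phenyl formate (formate ester, formed in the flask) | O=COc1c(OCC=C)cc(OCC=C)c(C=O)c1O | intermediate
4 | 2,3-dihydroxy-4,6-bis(prop-2-en-1-yloxy)benzaldehyde | O=Cc1c(OCC=C)cc(OCC=C)c(O)c1O | intermediate
5 | 2-hydroxy-3-methoxy-4,6-bis(prop-2-en-1-yloxy)benzaldehyde | COc1c(OCC=C)cc(OCC=C)c(C=O)c1O | intermediate
6 | methyl 2-hydroxy-2-(4-hydroxyphenyl)acetate (racemic) | COC(=O)C(O)c1ccc(O)cc1 | starting material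
7 | methyl 2-hydroxy-2-{4-[(3-methylbut-2-en-1-yl)oxy]phenyl}acetate (racemic) | COC(=O)C(O)c1ccc(OCC=C(C)C)cc1 | intermediate
8 | methyl 2-bromo-2-{4-[(3-methylbut-2-en-1-yl)oxy]phenyl}acetate (racemic) | COC(=O)C(Br)c1ccc(OCC=C(C)C)cc1 | intermediate
9 | methyl 2-[2-formyl-6-methoxy-3,5-bis(prop-2-en-1-yloxy)phenoxy]-2-{4-[(3-methylbut-2-en-1-yl)oxy]phenyl}acetate (racemic) | COC(=O)C(Oc1c(OC)c(OCC=C)cc(OCC=C)c1C=O)c1ccc(OCC=C(C)C)cc1 | intermediate
10 | methyl 2-{2-[(1,4-dimethyl-1,4-dihydro-5H-1,2,4-triazol-5-ylidene)(hydroxy)methyl]-6-methoxy-3,5-bis(prop-2-en-1-yloxy)phenoxy}-2-{4-[(3-methylbut-2-en-1-yl)oxy]phenyl}acetate (Breslow intermediate, formed in the flask; racemic, enol geometry not defined) | CN1N=CN(C)C1=C(O)c1c(OCC=C)cc(OCC=C)c(OC)c1OC(C(=O)OC)c1ccc(OCC=C(C)C)cc1 | intermediate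
11 | 8-methoxy-2-{4-[(3-methylbut-2-en-1-yl)oxy]phenyl}-5,7-bis(prop-2-en-1-yloxy)-2H-chromene-3,4-dione (chromane-3,4-dione, formed in the flask; racemic) | O=C1C(=O)c2c(OCC=C)cc(OCC=C)c(OC)c2OC1c1ccc(OCC=C(C)C)cc1 | intermediate
12 | 3-hydroxy-8-methoxy-2-{4-[(3-methylbut-2-en-1-yl)oxy]phenyl}-5,7-bis(prop-2-en-1-yloxy)-4H-chromen-4-one | COc1c(OCC=C)cc(OCC=C)c2c(=O)c(O)c(-c3ccc(OCC=C(C)C)cc3)oc12 | intermediate
13 | 3,5,7-trihydroxy-8-methoxy-2-{4-[(3-methylbut-2-en-1-yl)oxy]phenyl}-4H-chromen-4-one (3,5,7-trihydroxy-8-methoxy-4'-prenyloxyflavone) | COc1c(O)cc(O)c2c(=O)c(O)c(-c3ccc(OCC=C(C)C)cc3)oc12 | target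

## Step count and least certain steps

Total step count: 8. Longest linear sequence: 6 steps (steps 1, 2, 3, 6, 7, 8 from 1); the ring B branch (steps 4 and 5) joins at step 6.

Step 7 (key step, proposed new method). The most likely failure is that the carbene does not convert the doubly ortho-substituted, electron-rich aldehyde into its Breslow intermediate, or that the adduct to the ester reverts faster than it loses methoxide. The substrate would then sit in the reversible aldol manifold and nothing productive would drain it. The fallback uses known chemistry and changes the ring C closure to an oxidative one. It sets out from 5 and comes back at 12.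
- Addition of MeMgBr (2.2 equiv, THF, 0 °C) to 5 should give carbinol F1.
- Oxidation with MnO2 in CH2Cl2 should give acetophenone F2.
- Claisen–Schmidt condensation (KOH, EtOH, rt) with 4-prenyloxybenzaldehyde F3 should give chalcone F4. F3 is made by Williamson prenylation of the commercial para-hydroxy aldehyde.
- Algar–Flynn–Oyamada oxidation of F4 (H2O2, NaOH, MeOH, 0 °C to rt) should close ring C to 12. The para-alkoxy group of ring B favours the six-membered closure, and the isolated double bonds are inert to alkaline peroxide.

Step 2. The likely failures are oxidation of the second formyl group when local excess of peroxide meets product, and aerial oxidation of the electron-rich catecholate to a quinone during the basic phase. The fallback makes over-oxidation impossible by masking one formyl group; it sets out from 2 and comes back at 4. Acetalisation of 2 with one equivalent of ethane-1,2-diol (cat. TsOH, toluene, water removal) should give mono-dioxolane F5, with unreacted 2 and the bis-acetal recycled by hydrolysis. Dakin oxidation of the single remaining formyl group of F5 should give catechol acetal F6, and brief treatment with dilute aqueous HCl in acetone should release 4.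

Step 3. The likely failure is loss of regiocontrol, with methylation spreading to the chelated C2 oxygen or to both oxygens when the dianion is poorly soluble. The fallback reverses the order in which the two catechol oxygens are used and relies on acidity instead of nucleophilicity; it sets out from 4 (with 8) and comes back at 9. With one equivalent of KHCO3 in DMF only the more acidic, formyl-conjugated C2 hydroxyl is ionised and should be alkylated by 8 to give catechol monoether F7. The remaining C3 hydroxyl of F7 is then methylated (MeI, K2CO3, acetone) to give 9.

Step 8. The likely failures are slow ionisation of the prenyl ether once the allyl ethers are gone, and C-allylation of the liberated, electron-rich ring A at C6 by the allyl–palladium species if trapping by the amine is slow. The fallback replaces ionisation by double-bond migration, to which a trisubstituted alkene is inert; it sets out from 12 and comes back at 13. Isomerisation with [Ir(cod)(PMePh2)2]PF6 (activated with H2, THF, rt) should give the bis(prop-1-enyl) ether F8, and the two enol ethers are then hydrolysed with dilute aqueous HCl in acetone at rt, far milder than anything that ionises a prenyl ether.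

Step 6. The likely failure is slow substitution at the hindered, chelated phenoxide, which lets solvolysis of the electron-rich benzylic bromide and base-induced aldol addition of the product compete. The fallback activates the alcohol instead of the phenol: a Mitsunobu reaction (PPh3, DIAD, THF, 0 °C to rt) between phenol 5 and α-hydroxy ester 7 sets out from 5 and 7 and comes back at 9 without any new intermediate and without base.

## Further compounds

F1 | step 7 | 1-[2-hydroxy-3-methoxy-4,6-bis(prop-2-en-1-yloxy)phenyl]ethan-1-ol (racemic) | CC(O)c1c(O)c(OC)c(OCC=C)cc1OCC=C
F2 | step 7 | 1-[2-hydroxy-3-methoxy-4,6-bis(prop-2-en-1-yloxy)phenyl]ethan-1-one | CC(=O)c1c(O)c(OC)c(OCC=C)cc1OCC=C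
F3 | step 7 | 4-[(3-methylbut-2-en-1-yl)oxy]benzaldehyde | CC(C)=CCOc1ccc(C=O)cc1
F4 | step 7 | (2E)-1-[2-hydroxy-3-methoxy-4,6-bis(prop-2-en-1-yloxy)phenyl]-3-{4-[(3-methylbut-2-en-1-yl)oxy]phenyl}prop-2-en-1-one | COc1c(OCC=C)cc(OCC=C)c(C(=O)/C=C/c2ccc(OCC=C(C)C)cc2)c1O
F5 | step 2 | 3-(1,3-dioxolan-2-yl)-2-hydroxy-4,6-bis(prop-2-en-1-yloxy)benzaldehyde | O=Cc1c(O)c(C2OCCO2)c(OCC=C)cc1OCC=C
F6 | step 2 | 3-(1,3-dioxolan-2-yl)-4,6-bis(prop-2-en-1-yloxy)benzene-1,2-diol | Oc1c(O)c(C2OCCO2)c(OCC=C)cc1OCC=C
F7 | step 3 | methyl 2-[2-formyl-6-hydroxy-3,5-bis(prop-2-en-1-yloxy)phenoxy]-2-{4-[(3-methylbut-2-en-1-yl)oxy]phenyl}acetate (racemic) | COC(=O)C(Oc1c(O)c(OCC=C)cc(OCC=C)c1C=O)c1ccc(OCC=C(C)C)cc1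
F8 | step 8 | 3-hydroxy-8-methoxy-2-{4-[(3-methylbut-2-en-1-yl)oxy]phenyl}-5,7-bis[(1E)-prop-1-en-1-yloxy]-4H-chromen-4-one | COc1c(O/C=C/C)cc(O/C=C/C)c2c(=O)c(O)c(-c3ccc(OCC=C(C)C)cc3)oc12
F0 | step 6 | none | none
A1 | alternative 1 | 1-[2-hydroxy-3-methoxy-4,6-bis(methoxymethoxy)phenyl]ethan-1-one | CC(=O)c1c(O)c(OC)c(OCOC)cc1OCOC
A2 | alternative 1 | (2E)-1-[2-hydroxy-3-methoxy-4,6-bis(methoxymethoxy)phenyl]-3-{4-[(3-methylbut-2-en-1-yl)oxy]phenyl}prop-2-en-1-one | COCOc1cc(OCOC)c(C(=O)/C=C/c2ccc(OCC=C(C)C)cc2)c(O)c1OC
A3 | alternative 2 | methyl 3-[2-(methoxymethyl)-5-(methoxymethoxy)-6-{4-[(3-methylbut-2-en-1-yl)oxy]phenyl}-4-oxo-4H-pyran-3-yl]-3-oxopropanoate | COCc1oc(-c2ccc(OCC=C(C)C)cc2)c(OCOC)c(=O)c1C(=O)CC(=O)OC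
A4 | alternative 2 | 5,7-dihydroxy-8-methoxy-3-(methoxymethoxy)-2-{4-[(3-methylbut-2-en-1-yl)oxy]phenyl}-4H-chromen-4-one | COCOc1c(-c2ccc(OCC=C(C)C)cc2)oc2c(OC)c(O)cc(O)c2c1=O
A5 | alternative 3 | 2-methoxy-5-(prop-2-en-1-yloxy)benzene-1,3-diol | COc1c(O)cc(OCC=C)cc1O
A6 | alternative 3 | methyl 3-{4-[(3-methylbut-2-en-1-yl)oxy]phenyl}oxirane-2-carboxylate (racemic, cis/trans mixture) | COC(=O)C1OC1c1ccc(OCC=C(C)C)cc1
A7 | alternative 3 | methyl 2-hydroxy-3-[3-hydroxy-2-methoxy-5-(prop-2-en-1-yloxy)phenoxy]-3-{4-[(3-methylbut-2-en-1-yl)oxy]phenyl}propanoate (mixture of diastereomers) | COC(=O)C(O)C(Oc1cc(OCC=C)cc(O)c1OC)c1ccc(OCC=C(C)C)cc1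
A8 | alternative 3 | 3,7-dihydroxy-8-methoxy-2-{4-[(3-methylbut-2-en-1-yl)oxy]phenyl}-5-(prop-2-en-1-yloxy)-2,3-dihydro-4H-chromen-4-one (mixture of diastereomers) | COc1c(O)cc(OCC=C)c2c1OC(c1ccc(OCC=C(C)C)cc1)C(O)C2=O
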